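Two things are asked of these flasks: a row of end amounts and how that row runs.

the same everywhere: gas 25 mM (held)
- dawn: starting material 42 mM; run made earlier
- noon: starting material 110 mM; run made earlier
- larch: starting material 15 mM; time 8.0 min
- alder: starting material 40 mM; time 8.0 min
- elm: starting material 120 mM; time 8.0 min

| run | time / min | target / % | starting material / % |
|---|---|---|---|
| dawn | 0.333 | 1.6 | 98.4 |
| dawn | 0.667 | 5.8 | 93.7 |
| dawn | 1.00 | 10.7 | 89.4 |
| dawn | 2.00 | 27.9 | 71.8 |
| dawn | 4.00 | 56.9 | 42.2 |
| noon | 0.833 | 6.1 | 93.2 |
| noon | 1.50 | 14.6 | 85.6 |
| noon | 2.50 | 25.6 | 74.1 |
| noon | 3.00 | 31.2 | 68.7 |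
| noon | 4.00 | 41.8 | 58.2 |

(scatter of a reading: 0.5 percentage points)

* amount of target at the end, in percent of the starting material charged for larch, alder, elm, in this order
* how the row runs (falls all the way / rises all the way / falls, then rises / rises, then falls / hardly changes)

- what was read earlier has a scatter of 0.5 percentage points, one standard deviation
- at the start none of the gas is in solution
- "hardly changes" means that all values lie within two and a half points (for a concentration: within two and a half percent of the largest)

We write f for the fraction of the charge still starting material, g for the fraction that is target, and c for the charge.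

1. The last readings of target and starting material sum to 99.1% in dawn and 100% in noon, so we take g as what f has lost.

2. Late in dawn the flask loses 6.22 mM/min, a share of 0.266 /min of what is left. Late in noon it loses 12.1 mM/min, a share of 0.154 /min. Noon's rate is higher but its share is lower, so the loss is not first order; the rate bends towards a ceiling.

3. A straight line, rate = V − K·share, through these two pairs gives a ceiling V of 20.1 mM/min and a reading K of 52.4 mM, the half-speed concentration, at which the rate is half the ceiling. Far below K the loss is pseudo-first-order, with share V/K.

4. Integrated, the line reads K·(−ln f) + c·g = V·τ, where τ is the clock, the minutes of effective running. Dawn's last reading gives a clock that trails the real time by a lag of 0.550 min.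

5. With that lag, V·τ/K at 8.0 min is 2.86. Solving for f gives target 92.6% in larch and 88.8% in alder. For elm, trial steps starting at f = 0.5 move f to 26.1%, then 28.9%.

6. The weak link is the single lag. Noon reads 0.309 min, shorter than dawn's, and elm's 120 mM stands beside noon's 110 mM. With noon's lag, elm's number becomes 2.96, and one more step leaves f at 27.4%, so target 72.6%. We commit to a row that falls all the way.

The forecast gives 93%, 90% and 72%, falls all the way, in its words “yield falls steadily with charge”, the same direction as ours, with alder higher than ours.

The flasks give 92.6%, 89.0% and 73.2%: falls all the way.

    gas ⇌ coupling partner, rate k1*(csat - [coupling partner]) (kL = 0.0140 /s)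
    starting material + coupling partner → target + by-product (k = 0.280 /M/s)

Elm still holds 27% starting material at 8.00 min, and by 80.0 min it stands at 100% target. Put through K, elm's remainder reads a clock of 7.79 min of the 8.0 min, and larch's remainder of 7.42% reads 7.46 min.

The runs are calculated on assumed constants.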